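**Retrosynthetic overview**
1. Target 4 ⇐ hydroxy acid 3: the C16–O bond is made last by a carboxylate-directed allylic C–H acetoxylation of the methyl group that is already cis to CO2H. The alkene geometry is inherited; only the CIP label changes from 13E to 13Z.
2. 3 ⇐ spiro-epoxide 2: the C17–OH and the Δ7 alkene come from opening the 8,17-oxirane toward C7. 2 ⇐ 1 by epoxidation of the exocyclic alkene.
3. 1 is (−)-copalic acid, which supplies the trans-decalin and C5, C9 and C10 unchanged. No carbocycle and no C–C bond is formed; the only ring made (and reopened) is the oxirane.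

Assumption: (−)-copalic acid (ent-labda-8(17),13E-dien-15-oic acid), the main diterpene acid of commodity copaiba oleoresin and a catalogue compound, is taken as the purchasable starting material; its price as a pure compound is the weak point of this choice. Labdane numbering is used throughout.

**Step 1**
Reactants: 1 (−)-copalic acid, ent-labda-8(17),13E-dien-15-oic acid (5R,9R,10R)
Product: 2 (8S)-8,17-epoxy-ent-labd-13E-en-15-oic acid (5R,8S,9S,10R; oxirane oxygen on the ring face opposite the C10 methyl)
Conditions: mCPBA (1.1 equiv), CH2Cl2, 0 °C, 1 h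
Reagents that add atoms: mCPBA, O=C(OO)c1cccc(Cl)c1
Why: Prilezhaev epoxidation takes the electron-rich exocyclic 1,1-disubstituted alkene and leaves the conjugated enoic acid alkene, with the peracid approaching equatorially, anti to the axial C10 methyl, to set C8 as S (this centre is erased in step 2, so a minor epimer converges).

**Step 2**
Reactants: 2 (8S)-8,17-epoxy-ent-labd-13E-en-15-oic acid
Product: 3 17-hydroxy-ent-labda-7,13E-dien-15-oic acid (5R,9S,10R)
Conditions: Al(OiPr)3 (3 equiv), toluene, 110 °C; then 1 M HCl
Reagents that add atoms: none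
Why: Aluminium isopropoxide epoxide-to-allylic-alcohol isomerisation (Lewis-acid-assisted syn β-elimination through a six-membered transition state) breaks the tertiary C8–O bond and removes a proton from the unhindered C7 methylene rather than the shielded tertiary C9–H, giving the Δ7 alkene and the primary C17 alcohol without touching C9.

**Step 3**
Reactants: 3 17-hydroxy-ent-labda-7,13E-dien-15-oic acid
Product: 4 16-acetoxy-17-hydroxy-ent-labda-7,13Z-dien-15-oic acid (5R,9S,10R)
Conditions: Pd(OAc)2 (10 mol %), Ac-Gly-OH (20 mol %), 1,4-benzoquinone (2 equiv), NaOAc (1 equiv), AcOH (10 equiv), 1,4-dioxane, 45 °C, 24 h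
Reagents that add atoms: acetic acid, CC(=O)O
Why: Proposed new method: carboxylate-directed allylic C(sp3)–H acetoxylation of an (E)-β-methyl enoic acid, in which the κO-bound carboxylate of 3 lets ligand-assisted concerted metalation–deprotonation reach only the γ-methyl cis to CO2H (C16) through a planar six-membered palladacycle (an η1/η3-allyl with the carboxyl held anti), the trans C12–H2 and the ring allylic C–H bonds being out of reach; benzoquinone-promoted attack of acetate at the unhindered C16 terminus, distal to the electron-withdrawing carboxyl, forms the C16–O bond and returns the C13=C14 bond with CO2H and CH2OAc still cis (13Z), whereas closure of the bound carboxylate onto C16 would be a 5-endo process; benzoquinone reoxidises Pd(0), and the closest known reactions are Pd(II)/benzoquinone allylic C–H acetoxylation of terminal alkenes and carboxylate-directed Pd-catalysed C(sp3)–H acyloxylation and lactonisation of saturated and o-methylbenzoic acids.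

**Compound list**
1 | (−)-copalic acid, ent-labda-8(17),13E-dien-15-oic acid | C/C(=C\C(=O)O)CC[C@@H]1C(=C)CC[C@@H]2C(C)(C)CCC[C@@]12C | starting material
2 | (8S)-8,17-epoxy-ent-labd-13E-en-15-oic acid | C/C(=C\C(=O)O)CC[C@@H]1[C@]3(CO3)CC[C@@H]2C(C)(C)CCC[C@@]12C | intermediate
3 | 17-hydroxy-ent-labda-7,13E-dien-15-oic acid | C/C(=C\C(=O)O)CC[C@@H]1C(CO)=CC[C@@H]2C(C)(C)CCC[C@@]12C | intermediate
4 | 16-acetoxy-17-hydroxy-ent-labda-7,13Z-dien-15-oic acid | CC(=O)OC/C(=C\C(=O)O)CC[C@@H]1C(CO)=CC[C@@H]2C(C)(C)CCC[C@@]12C | target

**Total step count:** 3. **Longest linear sequence:** 3.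

**Steps most likely to fail**

Step 3 (the new reaction). The risks are: no directed C–H cleavage on this electron-poor allyl system; closure to the butenolide instead of acetate capture; syn/anti isomerisation of the allyl giving the 13E acetate; and oxidation or acetylation of the free C17 alcohol. The fallback uses known chemistry, sets out from 1 and comes back at 4, and is much longer than the main route, because every acyclic way of oxygenating C16 gives the wrong alkene geometry and the cis relationship has to be enforced through a lactone. Permanganate cleavage of the conjugated C13=C14 bond of 1 (KMnO4, MgSO4, acetone–water, 0 °C; expected to spare the hindered exocyclic alkene) gives ent-14,15-dinorlabd-8(17)-en-13-one F2. Kinetic enolisation at the methyl group (LDA, THF, −78 °C) and Davis oxaziridine give 16-hydroxy-ent-14,15-dinorlabd-8(17)-en-13-one F3. Bestmann's ylide (Ph3P=C=C=O, toluene, 110 °C; O-acylation then intramolecular Wittig) closes ent-labda-8(17),13-dien-15,16-olide F4 (lactone carbonyl C15, ring oxygen on C16), which fixes C16–O cis to C15. LiOH (THF–water) followed by allyl bromide in DMF traps the ring-opened carboxylate as allyl (13Z)-16-hydroxy-ent-labda-8(17),13-dien-15-oate F5, which is acetylated at once (Ac2O, pyridine, DMAP, 0 °C) to allyl (13Z)-16-acetoxy-ent-labda-8(17),13-dien-15-oate F6. Pd(PPh3)4 with morpholine (THF, 0 °C) removes the allyl ester to give (13Z)-16-acetoxy-ent-labda-8(17),13-dien-15-oic acid F7. A Schenck ene reaction of the exocyclic alkene (O2, TPP, hν, CH2Cl2, 0 °C) gives 16-acetoxy-17-hydroperoxy-ent-labda-7,13Z-dien-15-oic acid F8, which is reduced in the same flask with PPh3 to 4.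

Step 2. The risks are Meinwald rearrangement of the spiro-epoxide to the C17 aldehyde (then Meerwein–Ponndorf reduction) and proton loss from C9 to give the Δ8(9) isomer. The fallback sets out from 2 and comes back at 3 and replaces the polar opening by a radical one: Cp2TiCl (from Cp2TiCl2 and Mn, THF, room temperature, 3.5 equiv to allow for the free acid) opens the oxirane homolytically to the tertiary C8 radical, which loses a β-hydrogen from C7 to give 3. No new compound is made on the way.

Step 1. The risk is acid-triggered rearrangement of the tertiary spiro-epoxide by 3-chlorobenzoic acid or by the substrate's own acid. The fallback sets out from 1 and comes back at 3, bypassing 2: dye-sensitised photooxygenation (O2, TPP, hν, CH2Cl2, 0 °C; ene reaction with oxygen bonding at C17 and the hydrogen taken from C7) gives 17-hydroperoxy-ent-labda-7,13E-dien-15-oic acid F1, reduced in the same flask with PPh3 to 3.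

**Further compounds**
F1 | step 1 | 17-hydroperoxy-ent-labda-7,13E-dien-15-oic acid | C/C(=C\C(=O)O)CC[C@@H]1C(COO)=CC[C@@H]2C(C)(C)CCC[C@@]12C
F0 | step 2 | none | none
F2 | step 3 | ent-14,15-dinorlabd-8(17)-en-13-one | CC(=O)CC[C@@H]1C(=C)CC[C@@H]2C(C)(C)CCC[C@@]12C
F3 | step 3 | 16-hydroxy-ent-14,15-dinorlabd-8(17)-en-13-one | OCC(=O)CC[C@@H]1C(=C)CC[C@@H]2C(C)(C)CCC[C@@]12C
F4 | step 3 | ent-labda-8(17),13-dien-15,16-olide | O=C1OCC(CC[C@@H]2C(=C)CC[C@@H]3C(C)(C)CCC[C@@]23C)=C1
F5 | step 3 | allyl (13Z)-16-hydroxy-ent-labda-8(17),13-dien-15-oate | OC/C(=C\C(=O)OCC=C)CC[C@@H]1C(=C)CC[C@@H]2C(C)(C)CCC[C@@]12C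
F6 | step 3 | allyl (13Z)-16-acetoxy-ent-labda-8(17),13-dien-15-oate | CC(=O)OC/C(=C\C(=O)OCC=C)CC[C@@H]1C(=C)CC[C@@H]2C(C)(C)CCC[C@@]12C
F7 | step 3 | (13Z)-16-acetoxy-ent-labda-8(17),13-dien-15-oic acid | CC(=O)OC/C(=C\C(=O)O)CC[C@@H]1C(=C)CC[C@@H]2C(C)(C)CCC[C@@]12C
F8 | step 3 | 16-acetoxy-17-hydroperoxy-ent-labda-7,13Z-dien-15-oic acid | CC(=O)OC/C(=C\C(=O)O)CC[C@@H]1C(COO)=CC[C@@H]2C(C)(C)CCC[C@@]12C
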